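**Target and assumptions.** The target is all-trans (2S,3S,4S,5S)-2-(3,4-dimethoxyphenyl)-5-(3,4,5-trimethoxyphenyl)-3,4-dimethyltetrahydrofuran. I assume that oxidative homocoupling of the Evans (R)-auxiliary enolate gives the C2-symmetric (S,S) dimer, with the same facial sense as Evans alkylation. I assume the Friedel–Crafts step on veratrole goes para to OMe, giving the 3,4-dimethoxyphenyl ketone. I assume the C5 hydride delivery in the last step favours the trans isomer, and I give a thermodynamic fallback for it.

## Retrosynthesis
1. The THF ring is closed last by Et3SiH reductive etherification of hydroxy-hemiketal **10**, which sets C5.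
2. **10** comes from addition of 3,4,5-trimethoxyphenyllithium to lactone **8**.
3. **8** comes from lactonization of γ-hydroxy acid **7**, which comes from Noyori ATH of γ-keto acid **6**; the ATH sets C2. Ring order: lactone first, then THF.
4. **6** comes from Friedel–Crafts desymmetrization of C2-symmetric (S,S)-2,3-dimethylsuccinic anhydride **4** with veratrole.
5. **4** comes from diacid **3**, made by Evans oxidative homocoupling of propionimide **1**, which sets both methyl-bearing centres.

## Route

**Step 1**
Reactants: 1, (R)-4-benzyl-3-propionyloxazolidin-2-one (2 equiv)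
Product: 2, C2-symmetric bis-imide of (2S,3S)-2,3-dimethylsuccinic acid
Conditions: LDA, THF, –78 °C; then Fe(acac)3, –78 °C → rt
Reagents that add atoms: none
Why: Oxidative enolate homocoupling of the chelated Z-enolate couples the two α-carbons, each on its face anti to the benzyl group. This gives the trans-(S,S) dimer and sets both methyl stereocentres.

**Step 2**
Reactants: 2
Product: 3, (2S,3S)-2,3-dimethylsuccinic acid (the (R)-auxiliary is recovered)
Conditions: LiOH, H2O2, THF/H2O, 0 °C; then Na2SO3
Reagents that add atoms: water (O) and hydrogen peroxide (OO). LiOOH is the nucleophile, and the peracid is reduced to the acid by Na2SO3.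
Why: LiOOH cleaves the imide exocyclically (Evans hydrolysis) without epimerizing the α-centres.

**Step 3**
Reactants: 3
Product: 4, (3S,4S)-3,4-dimethyldihydrofuran-2,5-dione
Conditions: Ac2O, reflux
Reagents that add atoms: none (Ac2O only dehydrates and leaves as AcOH)
Why: Thermal dehydrative cyclization of the trans-diacid gives the trans-anhydride; no stereocentre is touched.

**Step 4**
Reactants: 4; 5, veratrole (1,2-dimethoxybenzene)
Product: 6, (2S,3S)-4-(3,4-dimethoxyphenyl)-2,3-dimethyl-4-oxobutanoic acid
Conditions: AlCl3 (2.2 equiv), CH2Cl2, 0 °C → rt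
Reagents that add atoms: none
Why: Friedel–Crafts acylation occurs para to OMe, and the C2-symmetric anhydride gives only one keto-acid regardless of which carbonyl opens. Only one stereocentre is enolizable and the other is locked as the acid, so the pair cannot racemize.

**Step 5**
Reactants: 6
Product: 7, (2S,3S,4S)-4-(3,4-dimethoxyphenyl)-4-hydroxy-2,3-dimethylbutanoic acid
Conditions: RuCl[(S,S)-TsDPEN](p-cymene) (1 mol %), HCO2H/Et3N (5:2), CH2Cl2, 35 °C
Reagents that add atoms: none (formate supplies H only)
Why: Noyori asymmetric transfer hydrogenation sets the benzylic carbinol as S under catalyst control, which also makes it trans to the adjacent methyl.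

**Step 6**
Reactants: 7
Product: 8, (3S,4S,5S)-5-(3,4-dimethoxyphenyl)-3,4-dimethyldihydrofuran-2(3H)-one
Conditions: TsOH·H2O (5 mol %), CH2Cl2, 25 °C, 4 Å MS
Reagents that add atoms: none
Why: Acid-catalysed Fischer-type γ-lactonization closes the first ring with retention at all three centres, giving the all-trans lactone.

**Step 7**
Reactants: 8; 9, 5-bromo-1,2,3-trimethoxybenzene
Product: 10, (2S,3S,4S)-4-(3,4-dimethoxyphenyl)-4-hydroxy-2,3-dimethyl-1-(3,4,5-trimethoxyphenyl)butan-1-one. It exists as the ring-chain tautomeric hemiketal, drawn as the open form.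
Conditions: 9 + n-BuLi, THF, –78 °C (gives 3,4,5-trimethoxyphenyllithium); then add 8 (1.0 equiv), –78 °C; NH4Cl quench
Reagents that add atoms: none (the aryl group comes from 9)
Why: Aryllithium addition to the lactone gives a stable lithium hemiketalate that does not over-add at –78 °C; no new stereocentre forms, and the existing ones are untouched.

**Step 8**
Reactants: 10
Product: 11, target (2S,3S,4S,5S)-5-methoxygalbelgin
Conditions: Et3SiH (3 equiv), BF3·OEt2 (2 equiv), CH2Cl2, –78 → –20 °C
Reagents that add atoms: none (Et3SiH supplies hydride only)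
Why: Intramolecular hemiketalization and ionization give a cyclic oxocarbenium that is reduced by hydride (ionic deoxygenation). C5 is set by hydride attack that is expected to give the 2,5-trans, all-trans isomer, which is also the thermodynamic isomer. Any cis isomer is removed by chromatography.

## Compound list
1 | (R)-4-benzyl-3-propionyloxazolidin-2-one | CCC(=O)N1[C@H](Cc2ccccc2)COC1=O | starting material
2 | (2S,3S)-1,4-bis[(R)-4-benzyl-2-oxooxazolidin-3-yl]-2,3-dimethylbutane-1,4-dione | O=C(N1[C@H](Cc2ccccc2)COC1=O)[C@@H](C)[C@H](C)C(=O)N1[C@H](Cc2ccccc2)COC1=O | intermediate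
3 | (2S,3S)-2,3-dimethylsuccinic acid | OC(=O)[C@@H](C)[C@H](C)C(=O)O | intermediate
4 | (3S,4S)-3,4-dimethyldihydrofuran-2,5-dione | C[C@@H]1C(=O)OC(=O)[C@H]1C | intermediate
5 | veratrole | COc1ccccc1OC | starting material
6 | (2S,3S)-4-(3,4-dimethoxyphenyl)-2,3-dimethyl-4-oxobutanoic acid | COc1ccc(C(=O)[C@@H](C)[C@H](C)C(=O)O)cc1OC | intermediate
7 | (2S,3S,4S)-4-(3,4-dimethoxyphenyl)-4-hydroxy-2,3-dimethylbutanoic acid | COc1ccc([C@@H](O)[C@@H](C)[C@H](C)C(=O)O)cc1OC | intermediate
8 | (3S,4S,5S)-5-(3,4-dimethoxyphenyl)-3,4-dimethyldihydrofuran-2(3H)-one | COc1ccc([C@H]2OC(=O)[C@@H](C)[C@@H]2C)cc1OC | intermediate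
9 | 5-bromo-1,2,3-trimethoxybenzene | COc1cc(Br)cc(OC)c1OC | starting material
10 | (2S,3S,4S)-4-(3,4-dimethoxyphenyl)-4-hydroxy-2,3-dimethyl-1-(3,4,5-trimethoxyphenyl)butan-1-one | COc1ccc([C@@H](O)[C@@H](C)[C@H](C)C(=O)c2cc(OC)c(OC)c(OC)c2)cc1OC | intermediate
11 | 5-methoxygalbelgin | COc1ccc([C@H]2O[C@H](c3cc(OC)c(OC)c(OC)c3)[C@@H](C)[C@@H]2C)cc1OC | target

**Total steps:** 8. **Longest linear sequence:** 8 steps, from 1 to 11.

## Three steps most likely to fail
1. **Step 1, oxidative homocoupling.** Yield or dr may be poor, giving meso or cis dimer. Fallback: skip steps 1–2 and resolve commercial (±)-trans-2,3-dimethylsuccinic acid as a diastereomeric salt with 1-phenylethylamine, used as whichever enantiomer delivers 3.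
2. **Step 5, ATH of the α-branched keto acid.** It may be slow or mismatched with the α-centre. Fallback: reduce 6 with NaBH4 (substrate control), lactonize, and separate the trans-lactone 8 from its cis epimer by chromatography.
3. **Step 8, stereo- and chemoselectivity of the reductive etherification.** It may give the 2,5-cis isomer or over-reduce a benzylic C–O bond. Fallback: reduce 10 with NaBH4 to the 1,4-diol, then cyclodehydrate with catalytic TsOH or CSA under reversible conditions, so the thermodynamic all-trans THF is obtained.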